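**Plan**

- Retrosynthesis: the C5 methoxy group and the saturated C4–C5 bond are taken back to a C4=C5 dienone. The C3a–allyl bond is cut to give an aromatic 2,3-dihydrobenzofuran-6-ol, and O1–C2 is cut to an open carbinol. Last, aryl–C2 and C3–C3a are cut together, to 3,4,5-trimethoxyphenyllithium, a (Z)-propenylboronic ester and a 2,4-dioxygenated aryl triflate.
- Forward: a three-component conjunctive coupling gives the open carbinol. Ring B (the dihydrofuran O1–C2–C3–C3a–C7a) is closed by Mitsunobu etherification. Ring A (C3a–C4–C5–C6–C7–C7a) is dearomatized by oxidative allylation, then reduced and hydroxylated at C5, and the hydroxyl is methylated.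
- Enabling feature: C2 carries both the aryl group and O1, and its neighbour C3 is bonded to C3a, which lies para to the C6 oxygen of ring A. Ring A can therefore be a phenol-level arene and C3a an sp2 electrophile. The array C2(aryl)(O)–C3(Me)–C3a is then the product pattern of a 1,2-metallate shift (aryl to C2, boron later replaced by oxygen) with capture at C3.
- Stereochemistry: C2 and C3 come from the Z-alkene geometry and the chiral palladium catalyst; C2 is inverted once in the Mitsunobu closure. C3a is set anti to the C3 methyl group. C5 is set anti to the pseudoaxial allyl group, which is also the equatorial, more stable epimer.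

Key step: step 5

Assumption: the antipode of the MandyPhos ligand is chosen so that the (1R,2S) product results; it is written as (Sp,Sp) and would be exchanged for (Rp,Rp) if a test reaction shows the opposite sense of induction.
Assumption: diol 2 is made in step 1 in case it cannot be purchased; compounds 1, 3, 5 and 9 are taken as commercial.

**Step 1**
Reactants: 1 acenaphthylene-1,2-dione
Product: 2 cis-1,2-dimethyl-1,2-dihydroacenaphthylene-1,2-diol (meso)
Conditions: AlMe3 (excess), toluene, 0 °C to rt; aqueous work-up
Reagents that add atoms: trimethylaluminium, C[Al](C)C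
Why: Double 1,2-addition of methyl to the 1,2-dione; the second methyl should enter anti to the first aluminium alkoxide on the rigid five-membered ring, giving the cis diol needed for a cyclic boronic ester.

**Step 2**
Reactants: 3 (Z)-prop-1-en-1-ylboronic acid; 2 cis-1,2-dimethyl-1,2-dihydroacenaphthylene-1,2-diol
Product: 4 (Z)-prop-1-enylboronic ester of diol 2
Conditions: MgSO4, CH2Cl2, rt
Reagents that add atoms: none
Why: Boronic ester formation from a boronic acid and a cis-1,2-diol, driven by removal of water; the Z geometry is not touched.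

**Step 3**
Reactants: 5 2,4-bis(benzyloxy)benzaldehyde
Product: 7 2,4-bis(benzyloxy)phenol, via aryl formate 6 (not isolated)
Conditions: mCPBA, CH2Cl2, 0 °C to rt; then K2CO3 (cat.), MeOH, rt
Reagents that add atoms: 3-chloroperoxybenzoic acid, O=C(OO)c1cccc(Cl)c1
Why: Baeyer–Villiger (Dakin-type) oxidation of an electron-rich benzaldehyde, in which the dialkoxyaryl group migrates to oxygen, followed by methanolysis of the formate.

**Step 4**
Reactants: 7 2,4-bis(benzyloxy)phenol
Product: 8 2,4-bis(benzyloxy)phenyl trifluoromethanesulfonate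
Conditions: Tf2O, pyridine, CH2Cl2, 0 °C
Reagents that add atoms: trifluoromethanesulfonic anhydride, O=S(=O)(OS(=O)(=O)C(F)(F)F)C(F)(F)F
Why: O-Sulfonylation of the phenol gives the aryl triflate electrophile; the benzyl ethers are inert.

**Step 5**
Reactants: 9 5-bromo-1,2,3-trimethoxybenzene; 4 (Z)-prop-1-enylboronic ester of diol 2; 8 2,4-bis(benzyloxy)phenyl trifluoromethanesulfonate
Product: 13 (1R,2S)-2-[2,4-bis(benzyloxy)phenyl]-1-(3,4,5-trimethoxyphenyl)propan-1-ol, via aryllithium 10 (not isolated), via borate complex 11 (not isolated), via boronic ester 12 (not isolated)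
Conditions: 9, t-BuLi (2 equiv), THF, −78 °C; add 4, −78 °C to rt; then Pd(OAc)2 (3 mol %), (Sp,Sp)-MandyPhos (3.6 mol %), 8, NaOTf, THF, 60 °C; then 3 M NaOH, 30% H2O2, 0 °C to rt
Reagents that add atoms: hydrogen peroxide, OO
Why: Oxidative addition of zerovalent palladium to triflate 8 gives a cationic arylpalladium species that binds the propenyl π bond of borate 11 and triggers a 1,2-metallate shift in which the 3,4,5-trimethoxyphenyl group moves from boron to the boron-bearing carbon anti to palladium (this makes the aryl–C2 bond), and reductive elimination from the resulting alkylpalladium then makes C3–C3a. The closest known reaction type is the palladium-catalysed enantioselective conjunctive cross-coupling of β-substituted alkenylboron ate complexes with aryl triflates. No ring is closed in this step. The two new stereocentres C2 and C3 arise together: their relative (syn) configuration follows from the Z geometry of the alkene and the stereospecific anti addition, their absolute configuration from the chiral ferrocenyl diphosphine, which decides the alkene face bound by palladium, and the C–B bond is then oxidised with retention. The step needs the metallate shift to outrun direct transmetalation of either boron-bound carbon group (biaryl or propenylarene formation), which the hindered diol 2 on boron should secure, while NaOTf removes the bromide that would otherwise block the cationic palladium centre.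

**Step 6**
Reactants: 13 (1R,2S)-2-[2,4-bis(benzyloxy)phenyl]-1-(3,4,5-trimethoxyphenyl)propan-1-ol
Product: 14 (1R,2S)-2-(2,4-dihydroxyphenyl)-1-(3,4,5-trimethoxyphenyl)propan-1-ol
Conditions: H2 (1 atm), 10% Pd/C, EtOAc/EtOH, rt
Reagents that add atoms: none
Why: Hydrogenolysis of the two aryl benzyl ethers under neutral conditions should leave the secondary benzylic alcohol and both stereocentres untouched.

**Step 7**
Reactants: 14 (1R,2S)-2-(2,4-dihydroxyphenyl)-1-(3,4,5-trimethoxyphenyl)propan-1-ol
Product: 15 (2S,3S)-3-methyl-2-(3,4,5-trimethoxyphenyl)-2,3-dihydro-1-benzofuran-6-ol (2,3-trans)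
Conditions: PPh3, DIAD, THF (dilute), 0 °C to rt
Reagents that add atoms: none
Why: Intramolecular Mitsunobu etherification (5-exo-tet): only the ortho phenol can reach the activated benzylic carbon, and displacement with inversion at C2 turns the syn carbinol into the 2,3-trans ring B; any ionisation of the electron-rich benzylic centre should also close to the more stable trans isomer.

**Step 8**
Reactants: 15 (2S,3S)-3-methyl-2-(3,4,5-trimethoxyphenyl)-2,3-dihydro-1-benzofuran-6-ol
Product: 16 (2S,3S,3aR)-3-methyl-3a-(prop-2-en-1-yl)-2-(3,4,5-trimethoxyphenyl)-3,3a-dihydro-1-benzofuran-6(2H)-one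
Conditions: PhI(OAc)2, allylSiMe3 (excess), (CF3)2CHOH/CH2Cl2, −20 °C
Reagents that add atoms: allyltrimethylsilane, C=CC[Si](C)(C)C
Why: Oxidative Hosomi–Sakurai allylation of a para-alkylphenol with a trivalent iodine oxidant: the phenoxonium ion of ring A should be captured at the para carbon C3a from the face anti to the C3 methyl group, which sets the quaternary centre and leaves a dienone that cannot rearomatize.

**Step 9**
Reactants: 16 (2S,3S,3aR)-3-methyl-3a-(prop-2-en-1-yl)-2-(3,4,5-trimethoxyphenyl)-3,3a-dihydro-1-benzofuran-6(2H)-one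
Product: 18 (2S,3S,3aR,5R)-5-hydroxy-3-methyl-3a-(prop-2-en-1-yl)-2-(3,4,5-trimethoxyphenyl)-3,3a,4,5-tetrahydro-1-benzofuran-6(2H)-one, via potassium enolate 17 (not isolated)
Conditions: K[(s-Bu)3BH], THF, −78 °C; then 2-(phenylsulfonyl)-3-phenyloxaziridine, −78 °C; AcOH quench
Reagents that add atoms: 2-(phenylsulfonyl)-3-phenyloxaziridine, O=S(=O)(N1OC1c1ccccc1)c1ccccc1
Why: Conjugate hydride addition should occur at C4 of the only true enone arm (the C7=C7a arm is a deactivated vinylogous ester and the allyl group is inert), and enolate hydroxylation of the resulting potassium enolate should occur at C5 anti to the pseudoaxial allyl group, giving the 5R alcohol, which is also the equatorial epimer.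

**Step 10**
Reactants: 18 (2S,3S,3aR,5R)-5-hydroxy-3-methyl-3a-(prop-2-en-1-yl)-2-(3,4,5-trimethoxyphenyl)-3,3a,4,5-tetrahydro-1-benzofuran-6(2H)-one
Product: 19 (2S,3S,3aR,5R)-5-methoxy-3-methyl-3a-(prop-2-en-1-yl)-2-(3,4,5-trimethoxyphenyl)-3,3a,4,5-tetrahydro-1-benzofuran-6(2H)-one
Conditions: MeI (excess), Ag2O, 4 Å MS, CH2Cl2, rt, dark
Reagents that add atoms: iodomethane, CI
Why: Purdie methylation of the secondary α-hydroxy ketone under near-neutral conditions; should C5 epimerise, it is expected to converge on the same equatorial isomer.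

**Compound list**

1 | acenaphthylene-1,2-dione | O=C1C(=O)c2cccc3cccc1c23 | starting material
2 | cis-1,2-dimethyl-1,2-dihydroacenaphthylene-1,2-diol (meso) | O[C@]1(C)c2cccc3cccc(c23)[C@]1(C)O | intermediate
3 | (Z)-prop-1-en-1-ylboronic acid | C/C=C\B(O)O | starting material
4 | (Z)-prop-1-enylboronic ester of diol 2 | C/C=C\B1O[C@]2(C)c3cccc4cccc(c34)[C@]2(C)O1 | intermediate
5 | 2,4-bis(benzyloxy)benzaldehyde | O=Cc1ccc(OCc2ccccc2)cc1OCc1ccccc1 | starting material
6 | 2,4-bis(benzyloxy)phenyl formate (not isolated) | O=COc1ccc(OCc2ccccc2)cc1OCc1ccccc1 | intermediate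
7 | 2,4-bis(benzyloxy)phenol | Oc1ccc(OCc2ccccc2)cc1OCc1ccccc1 | intermediate
8 | 2,4-bis(benzyloxy)phenyl trifluoromethanesulfonate | FC(F)(F)S(=O)(=O)Oc1ccc(OCc2ccccc2)cc1OCc1ccccc1 | intermediate
9 | 5-bromo-1,2,3-trimethoxybenzene | COc1cc(Br)cc(OC)c1OC | starting material
10 | 3,4,5-trimethoxyphenyllithium (not isolated) | [Li]c1cc(OC)c(OC)c(OC)c1 | intermediate
11 | lithium [(Z)-prop-1-enyl](3,4,5-trimethoxyphenyl)borate of diol 2 (not isolated; configuration at boron not defined) | [Li+].C/C=C\[B-]1(c2cc(OC)c(OC)c(OC)c2)O[C@]2(C)c3cccc4cccc(c34)[C@]2(C)O1 | intermediate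
12 | boronic ester of diol 2 at C1 of 2-[2,4-bis(benzyloxy)phenyl]-1-(3,4,5-trimethoxyphenyl)propane (not isolated; same spatial arrangement as 13, descriptors 1R,2R) | C[C@@H](c1ccc(OCc2ccccc2)cc1OCc1ccccc1)[C@@H](B1O[C@]2(C)c3cccc4cccc(c34)[C@]2(C)O1)c1cc(OC)c(OC)c(OC)c1 | intermediate
13 | (1R,2S)-2-[2,4-bis(benzyloxy)phenyl]-1-(3,4,5-trimethoxyphenyl)propan-1-ol | C[C@@H](c1ccc(OCc2ccccc2)cc1OCc1ccccc1)[C@@H](O)c1cc(OC)c(OC)c(OC)c1 | intermediate
14 | (1R,2S)-2-(2,4-dihydroxyphenyl)-1-(3,4,5-trimethoxyphenyl)propan-1-ol | C[C@@H](c1ccc(O)cc1O)[C@@H](O)c1cc(OC)c(OC)c(OC)c1 | intermediate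
15 | (2S,3S)-3-methyl-2-(3,4,5-trimethoxyphenyl)-2,3-dihydro-1-benzofuran-6-ol | C[C@H]1c2ccc(O)cc2O[C@@H]1c1cc(OC)c(OC)c(OC)c1 | intermediate
16 | (2S,3S,3aR)-3-methyl-3a-(prop-2-en-1-yl)-2-(3,4,5-trimethoxyphenyl)-3,3a-dihydro-1-benzofuran-6(2H)-one | C=CC[C@]12C=CC(=O)C=C1O[C@H](c1cc(OC)c(OC)c(OC)c1)[C@H]2C | intermediate
17 | potassium dienolate formed by hydride addition at C4 of 16 (not isolated) | [K+].C=CC[C@]12CC=C([O-])C=C1O[C@H](c1cc(OC)c(OC)c(OC)c1)[C@H]2C | intermediate
18 | (2S,3S,3aR,5R)-5-hydroxy-3-methyl-3a-(prop-2-en-1-yl)-2-(3,4,5-trimethoxyphenyl)-3,3a,4,5-tetrahydro-1-benzofuran-6(2H)-one | C=CC[C@]12C[C@@H](O)C(=O)C=C1O[C@H](c1cc(OC)c(OC)c(OC)c1)[C@H]2C | intermediate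
19 | (2S,3S,3aR,5R)-5-methoxy-3-methyl-3a-(prop-2-en-1-yl)-2-(3,4,5-trimethoxyphenyl)-3,3a,4,5-tetrahydro-1-benzofuran-6(2H)-one | C=CC[C@]12C[C@@H](OC)C(=O)C=C1O[C@H](c1cc(OC)c(OC)c(OC)c1)[C@H]2C | target

**Step count and risks**

Total step count: 10. Longest linear sequence: 8 steps (steps 3 to 10; the branch through steps 1 and 2 is equally long).

Steps most likely to fail:

1. Step 5. The borate may undergo direct transmetalation to palladium (plain cross-coupling), the electron-rich, ortho-substituted arylpalladium species may form or bind the alkene too slowly, or enantioselectivity may erode with the Z-alkene. The fallback sets out from 8 and comes back at 13, and makes the aryl–C2 bond by carbonyl addition instead. Suzuki–Miyaura vinylation of 8 with potassium vinyltrifluoroborate (PdCl2(dppf), K2CO3) should give 2,4-bis(benzyloxy)-1-ethenylbenzene F1. Rhodium-catalysed asymmetric hydroformylation (Rh(acac)(CO)2, chiral bis(diazaphospholane) ligand, CO/H2) should give the branched aldehyde (2S)-2-[2,4-bis(benzyloxy)phenyl]propanal F2. Addition of 3,4,5-trimethoxyphenylmagnesium bromide F3, made from 9 and magnesium, at −78 °C under Felkin–Anh control (attack anti to the aryl group) should then give the syn carbinol 13.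

2. Step 8. The phenoxonium ion may lose the C3 proton (quinone methide formation and aromatization to the benzofuran), the silane may attack C5 or C7 instead of C3a, or facial selectivity may be poor. The fallback sets out from 15 and comes back at 16, and separates oxidation from C–C bond formation. PhI(OAc)2 in methanol at 0 °C, where the solvent captures the cation at C3a, should give the quinol ether (2S,3R,3aS)-3a-methoxy-3-methyl-2-(3,4,5-trimethoxyphenyl)-3,3a-dihydro-1-benzofuran-6(2H)-one F4 (either C3a epimer serves). Ionisation with Me3SiOTf in CH2Cl2 at −78 °C in the presence of excess allyltrimethylsilane, with no oxidant and no acetate base present, should then give 16 by Hosomi–Sakurai substitution anti to the C3 methyl group.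

3. Step 9. The hydride may add 1,2 to the dienone carbonyl, or the enolate may add to the sulfonylimine by-product or be hydroxylated with poor facial selectivity. The fallback sets out from 16 and comes back at 18. Copper hydride-catalysed conjugate hydrosilylation ([(Ph3P)CuH]6 cat., PhMe2SiH, toluene, rt) should give the silyl dienol ether dimethyl(phenyl)silyl enol ether of 4,5-dihydro-16 F5. Rubottom oxidation (dimethyldioxirane, acetone, −40 °C, then mild acid) should then give 18.

**Further compounds**

F1 | step 5 | 2,4-bis(benzyloxy)-1-ethenylbenzene | C=Cc1ccc(OCc2ccccc2)cc1OCc1ccccc1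
F2 | step 5 | (2S)-2-[2,4-bis(benzyloxy)phenyl]propanal | C[C@@H](c1ccc(OCc2ccccc2)cc1OCc1ccccc1)C=O
F3 | step 5 | 3,4,5-trimethoxyphenylmagnesium bromide | COc1cc([Mg]Br)cc(OC)c1OC
F4 | step 8 | (2S,3R,3aS)-3a-methoxy-3-methyl-2-(3,4,5-trimethoxyphenyl)-3,3a-dihydro-1-benzofuran-6(2H)-one | CO[C@]12C=CC(=O)C=C1O[C@H](c1cc(OC)c(OC)c(OC)c1)[C@H]2C
F5 | step 9 | dimethyl(phenyl)silyl enol ether of 4,5-dihydro-16 | C=CC[C@]12CC=C(O[Si](C)(C)c3ccccc3)C=C1O[C@H](c1cc(OC)c(OC)c(OC)c1)[C@H]2C
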